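**Plan**

1. Retrosynthetic cuts, in order: the two O–Si bonds; the C7–O benzoate; C1–C7 (Stille); the C6–O bond together with contraction of the cyclohexene to a 6,6-dibromobicyclo[3.1.0]hexane (C1 becomes the CBr2 carbon, C2–C6 the shared cyclopropane bond); the cyclopropane bonds C1–C2 and C1–C6 (dibromocarbene); the C5–O benzoate; C2=C6 (metathesis); C5–C6 (vinyl Grignard); back to D-xylose.
2. Enabling feature: in the ring C1(=C2)–C3–C4–C5–C6 the allylic C6 hydroxyl lies next to C1 and cis to the C5 benzoate. A 1-bromocyclohexene with this cis O5/O6 pair is what the allyl cation C2–C1(Br)–C6 gives once the carbonyl of the C5 benzoate has closed on C6.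
3. Forward order: the xylofuranoside (a temporary ring) is opened to an enal, a cyclopentene is closed by metathesis, C1 is added as a fused dibromocyclopropane, the cyclohexene arises by ring expansion, and C7 is joined last.
4. Stereochemistry: C3 and C4 are C3 and C2 of D-xylose; C5 comes from a Felkin–Anh vinyl addition followed by Mitsunobu inversion; C6 is delivered cis by the C5 benzoate.

Key step: step 9

Remark: ring atoms carry the target numbering throughout (C1 bears C7, C2 is the alkene CH, C3 to C6 bear oxygen), also in the five-membered and bicyclic intermediates, where C2 and C6 are bonded to each other.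

**Step 1**
Reactants: 1 D-xylose
Product: 2 methyl D-xylofuranoside (anomeric mixture)
Conditions: MeOH, HCl (cat., anhydrous), 20 °C, short reaction time
Reagents that add atoms: methanol, CO
Why: Fischer glycosidation under kinetic control gives the five-membered methyl glycoside before the pyranoside forms, and the anomeric centre is of no consequence because it is destroyed in step 4.

**Step 2**
Reactants: 2 methyl D-xylofuranoside
Product: 3 methyl 5-deoxy-5-iodo-D-xylofuranoside (anomeric mixture)
Conditions: PPh3, I2, imidazole, THF, 65 °C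
Reagents that add atoms: iodine, II
Why: Appel-type iodination (SN2 displacement of the alkoxyphosphonium ion by iodide) is selective for the only primary hydroxyl over the two secondary ones.

**Step 3**
Reactants: 3 methyl 5-deoxy-5-iodo-D-xylofuranoside
Product: 4 methyl 2,3-bis-O-(tert-butyldimethylsilyl)-5-deoxy-5-iodo-D-xylofuranoside (anomeric mixture)
Conditions: TBSOTf, 2,6-lutidine, CH2Cl2, 0 °C
Reagents that add atoms: tert-butyldimethylsilyl triflate, CC(C)(C)[Si](C)(C)OS(=O)(=O)C(F)(F)F
Why: Silylation of both secondary hydroxyls with a silyl triflate and a hindered pyridine base is standard and avoids alkoxide conditions, under which the C3 oxygen could displace the cis C5 iodide.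

**Step 4**
Reactants: 4 methyl 2,3-bis-O-(tert-butyldimethylsilyl)-5-deoxy-5-iodo-D-xylofuranoside
Product: 5 (2R,3S)-2,3-bis(tert-butyldimethylsilyloxy)pent-4-enal
Conditions: Zn (activated dust), THF–H2O 9:1, ultrasound, 40 °C; used at once
Reagents that add atoms: none
Why: Zinc inserts into the C–I bond and the organozinc fragments with opening of the furanose ring and loss of methoxide (Bernet–Vasella fragmentation), which leaves the two xylose stereocentres untouched.

**Step 5**
Reactants: 5 (2R,3S)-2,3-bis(tert-butyldimethylsilyloxy)pent-4-enal; 6 vinylmagnesium bromide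
Product: 7 (3S,4S,5S)-4,5-bis(tert-butyldimethylsilyloxy)hepta-1,6-dien-3-ol
Conditions: THF, −78 °C
Reagents that add atoms: vinylmagnesium bromide (6), C=C[Mg]Br
Why: Felkin–Anh addition of the Grignard reagent to the α-silyloxy aldehyde (non-chelating silyl ethers, the β-silyloxy group favouring the same face) should set the new carbinol centre anti to the neighbouring silyl ether, and the minor 3-epimer is removed by chromatography here or after step 6.

**Step 6**
Reactants: 7 (3S,4S,5S)-4,5-bis(tert-butyldimethylsilyloxy)hepta-1,6-dien-3-ol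
Product: 8 (1S,4S,5S)-4,5-bis(tert-butyldimethylsilyloxy)cyclopent-2-en-1-ol (hydroxyl cis to the adjacent silyl ether)
Conditions: second-generation Grubbs catalyst (H2IMes)(PCy3)Cl2Ru=CHPh (3 mol %), CH2Cl2, 40 °C
Reagents that add atoms: none
Why: Ring-closing metathesis of the 1,6-diene to a cyclopentene with loss of ethylene tolerates the free allylic alcohol and the silyl ethers and forms no stereocentre.

**Step 7**
Reactants: 8 (1S,4S,5S)-4,5-bis(tert-butyldimethylsilyloxy)cyclopent-2-en-1-ol; 9 benzoic acid
Product: 10 (1R,4S,5S)-4,5-bis(tert-butyldimethylsilyloxy)cyclopent-2-en-1-yl benzoate (all-trans)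
Conditions: PPh3, DIAD, toluene, 0 → 20 °C
Reagents that add atoms: benzoic acid (9), OC(=O)c1ccccc1
Why: Mitsunobu esterification displaces the alkoxyphosphonium ion by benzoate in an SN2 step and so inverts the carbinol centre, which places the benzoate trans to the neighbouring silyl ether as C5 of the target requires.

**Step 8**
Reactants: 10 (1R,4S,5S)-4,5-bis(tert-butyldimethylsilyloxy)cyclopent-2-en-1-yl benzoate; 11 bromoform
Product: 12 6,6-dibromo-3,4-bis(tert-butyldimethylsilyloxy)bicyclo[3.1.0]hexan-2-yl benzoate (cyclopropane on the face opposite the C5 benzoate and the C3 silyl ether)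
Conditions: 50% aq NaOH, BnEt3NCl (cat.), CH2Cl2, ultrasound, 20 °C
Reagents that add atoms: bromoform (11), BrC(Br)Br
Why: Cyclopropanation with dibromocarbene generated under phase-transfer conditions should occur on the face opposite the two allylic oxygen substituents, hydroxide staying in the aqueous phase so that the hindered benzoate survives, and the configuration of the cyclopropane is lost again in step 9.

**Step 9**
Reactants: 12 6,6-dibromo-3,4-bis(tert-butyldimethylsilyloxy)bicyclo[3.1.0]hexan-2-yl benzoate
Product: 16 3-bromo-2-hydroxy-5,6-bis(tert-butyldimethylsilyloxy)cyclohex-3-en-1-yl benzoate (C5 benzoate and C6 hydroxyl cis in target numbering), via 2-bromoallyl cation 13 (not isolated), via dioxolanylium ion 14 (not isolated), via orthoacid 15 (not isolated)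
Conditions: AgBF4 (2 equiv), CaCO3, acetone–H2O 10:1, dark, 20 → 45 °C
Reagents that add atoms: water, O
Why: Proposed new method: AgBF4 abstracts the bromide that lies under the five-membered ring while the C2–C6 bond opens in a disrotatory two-electron electrocyclic step, so the six-membered ring arises by ring expansion, without a ring-closing bond, as the 2-bromoallyl cation 13 spread over C2–C1–C6; the closest known reaction type is the silver-promoted ring expansion of gem-dibromocyclopropanes with capture of the allyl cation by an added or tethered nucleophile, and capture by a vicinal ester is the untested part. The carbonyl oxygen of the C5 benzoate then closes on C6 in a 5-exo-trig mode to the cis-fused 1,3-dioxolan-2-ylium ion 14, the participation known from the second stage of a Woodward cis-hydroxylation, water adds to the acyl carbon, and orthoacid 15 opens to the hydroxy benzoate. The new C6 stereocentre is controlled by C5, because the tethered carbonyl reaches C6 only from the face that carries the C5 oxygen, so the C6–O bond forms cis to it whichever face the cyclopropane occupied. The step needs capture at C6 and not at C2, which the tether secures (closure on C2 would need a seven-membered ring), and it needs the benzoyl group to stay on O5 when 15 opens. For that the route counts on the known preference of cis-fused 2-hydroxy-1,3-dioxolanes on six-membered rings for the axial ester and the equatorial alcohol: the two bulky trans silyl ethers at C3 and C4 are expected to sit diaxial, which holds the C5–O bond axial and the C6–O bond pseudoequatorial, and O6, allylic and next to the bromoalkene, is also the better leaving group. CaCO3 takes up the HBF4 that is set free, which spares the silyl ethers and keeps acid from catalysing acyl migration afterwards.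

**Step 10**
Reactants: 16 3-bromo-2-hydroxy-5,6-bis(tert-butyldimethylsilyloxy)cyclohex-3-en-1-yl benzoate; 17 (tributylstannyl)methanol
Product: 18 2-hydroxy-3-(hydroxymethyl)-5,6-bis(tert-butyldimethylsilyloxy)cyclohex-3-en-1-yl benzoate
Conditions: Pd(PPh3)4 (zerovalent palladium, 5 mol %), 1,4-dioxane, 90 °C
Reagents that add atoms: (tributylstannyl)methanol (17), CCCC[Sn](CCCC)(CCCC)CO
Why: Stille coupling of the alkenyl bromide with the hydroxymethylstannane forms the C1–C7 bond without touching the alkene position and tolerates the free hydroxyl, the ester and the silyl ethers.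

**Step 11**
Reactants: 18 2-hydroxy-3-(hydroxymethyl)-5,6-bis(tert-butyldimethylsilyloxy)cyclohex-3-en-1-yl benzoate; 19 benzoyl chloride
Product: 20 [5-(benzoyloxy)-6-hydroxy-3,4-bis(tert-butyldimethylsilyloxy)cyclohex-1-en-1-yl]methyl benzoate
Conditions: 2,4,6-collidine, CH2Cl2, −40 → 0 °C
Reagents that add atoms: benzoyl chloride (19), O=C(Cl)c1ccccc1
Why: Acylation with an acid chloride and the hindered base collidine at low temperature is selective for the primary allylic hydroxyl over the secondary C6 hydroxyl, which is flanked by C1 and C5.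

**Step 12**
Reactants: 20 [5-(benzoyloxy)-6-hydroxy-3,4-bis(tert-butyldimethylsilyloxy)cyclohex-1-en-1-yl]methyl benzoate
Product: 21 [(3S,4R,5R,6R)-5-(benzoyloxy)-3,4,6-trihydroxycyclohex-1-en-1-yl]methyl benzoate (CNP0198957.7)
Conditions: HF·pyridine, THF–pyridine, 0 → 20 °C
Reagents that add atoms: none
Why: Cleavage of the two silyl ethers with buffered HF·pyridine is mildly acidic, so the benzoates should neither hydrolyse nor migrate, and no stereocentre is touched.

**Compound list**

1 | D-xylose | O=C[C@H](O)[C@@H](O)[C@H](O)CO | starting material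
2 | methyl D-xylofuranoside (anomeric mixture) | COC1O[C@H](CO)[C@H](O)[C@H]1O | intermediate
3 | methyl 5-deoxy-5-iodo-D-xylofuranoside (anomeric mixture) | COC1O[C@H](CI)[C@H](O)[C@H]1O | intermediate
4 | methyl 2,3-bis-O-(tert-butyldimethylsilyl)-5-deoxy-5-iodo-D-xylofuranoside (anomeric mixture) | COC1O[C@H](CI)[C@H](O[Si](C)(C)C(C)(C)C)[C@H]1O[Si](C)(C)C(C)(C)C | intermediate
5 | (2R,3S)-2,3-bis(tert-butyldimethylsilyloxy)pent-4-enal | O=C[C@H](O[Si](C)(C)C(C)(C)C)[C@@H](O[Si](C)(C)C(C)(C)C)C=C | intermediate
6 | vinylmagnesium bromide | C=C[Mg]Br | starting material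
7 | (3S,4S,5S)-4,5-bis(tert-butyldimethylsilyloxy)hepta-1,6-dien-3-ol | C=C[C@H](O)[C@H](O[Si](C)(C)C(C)(C)C)[C@@H](O[Si](C)(C)C(C)(C)C)C=C | intermediate
8 | (1S,4S,5S)-4,5-bis(tert-butyldimethylsilyloxy)cyclopent-2-en-1-ol | C1=C[C@H](O[Si](C)(C)C(C)(C)C)[C@@H](O[Si](C)(C)C(C)(C)C)[C@H]1O | intermediate
9 | benzoic acid | OC(=O)c1ccccc1 | starting material
10 | (1R,4S,5S)-4,5-bis(tert-butyldimethylsilyloxy)cyclopent-2-en-1-yl benzoate | C1=C[C@H](O[Si](C)(C)C(C)(C)C)[C@@H](O[Si](C)(C)C(C)(C)C)[C@@H]1OC(=O)c2ccccc2 | intermediate
11 | bromoform | BrC(Br)Br | starting material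
12 | 6,6-dibromo-3,4-bis(tert-butyldimethylsilyloxy)bicyclo[3.1.0]hexan-2-yl benzoate (cyclopropane anti to the benzoate and the C3 silyl ether) | BrC1(Br)[C@H]2[C@H](O[Si](C)(C)C(C)(C)C)[C@@H](O[Si](C)(C)C(C)(C)C)[C@H](OC(=O)c3ccccc3)[C@@H]12 | intermediate
13 | 2-bromoallyl cation C2–C1(Br)–C6 in the six-membered ring (tetrafluoroborate) | BrC1=C[C@H](O[Si](C)(C)C(C)(C)C)[C@@H](O[Si](C)(C)C(C)(C)C)[C@H](OC(=O)c2ccccc2)[CH+]1.F[B-](F)(F)F | intermediate (not isolated)
14 | cis-fused 2-phenyl-1,3-dioxolan-2-ylium ion across O5/O6 (tetrafluoroborate) | BrC1=C[C@H](O[Si](C)(C)C(C)(C)C)[C@@H](O[Si](C)(C)C(C)(C)C)[C@@H]2OC(c3ccccc3)=[O+][C@H]12.F[B-](F)(F)F | intermediate (not isolated)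
15 | orthoacid, cis-fused 2-hydroxy-2-phenyl-1,3-dioxolane across O5/O6 | BrC1=C[C@H](O[Si](C)(C)C(C)(C)C)[C@@H](O[Si](C)(C)C(C)(C)C)[C@@H]2OC(O)(c3ccccc3)O[C@H]12 | intermediate (not isolated)
16 | 3-bromo-2-hydroxy-5,6-bis(tert-butyldimethylsilyloxy)cyclohex-3-en-1-yl benzoate (1,2-cis, 1,6-trans, 5,6-trans) | BrC1=C[C@H](O[Si](C)(C)C(C)(C)C)[C@@H](O[Si](C)(C)C(C)(C)C)[C@H](OC(=O)c2ccccc2)[C@@H]1O | intermediate
17 | (tributylstannyl)methanol | CCCC[Sn](CCCC)(CCCC)CO | starting material
18 | 2-hydroxy-3-(hydroxymethyl)-5,6-bis(tert-butyldimethylsilyloxy)cyclohex-3-en-1-yl benzoate (configuration as in 16) | OCC1=C[C@H](O[Si](C)(C)C(C)(C)C)[C@@H](O[Si](C)(C)C(C)(C)C)[C@H](OC(=O)c2ccccc2)[C@@H]1O | intermediate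
19 | benzoyl chloride | O=C(Cl)c1ccccc1 | starting material
20 | [5-(benzoyloxy)-6-hydroxy-3,4-bis(tert-butyldimethylsilyloxy)cyclohex-1-en-1-yl]methyl benzoate (configuration as in 21) | O=C(OCC1=C[C@H](O[Si](C)(C)C(C)(C)C)[C@@H](O[Si](C)(C)C(C)(C)C)[C@H](OC(=O)c2ccccc2)[C@@H]1O)c1ccccc1 | intermediate
21 | [(3S,4R,5R,6R)-5-(benzoyloxy)-3,4,6-trihydroxycyclohex-1-en-1-yl]methyl benzoate | O=C(OCC1=C[C@H](O)[C@@H](O)[C@H](OC(=O)c2ccccc2)[C@@H]1O)c1ccccc1 | target

Total step count: 12. Longest linear sequence: 12 steps (1 → 21).

**Steps most likely to fail**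

1. Step 9 (Proposed new method). What may go wrong: acyl transfer to O6 when the orthoacid opens; capture of the cation by water before the ester closes (at C2, or from the wrong face at C6); loss of silyl groups to the acid set free. The fallback uses known reactions only, sets out from 12 and comes back at 18. Heating 12 in toluene at 110 °C opens the cyclopropane thermally with return of bromide and gives the allylic bromide F1 (a vicinal bromo benzoate; its allylic isomer would serve as well). Zinc dust in THF–AcOH removes bromide and benzoate by reductive β-elimination, the reaction that turns acylated glycosyl bromides into glycals, and gives the 2-bromo-1,3-diene F2. OsO4 (cat.) with N-methylmorpholine N-oxide dihydroxylates the bromine-free C5=C6 alkene on the face opposite the allylic C4 silyl ether and gives the cis-diol F3. Stille hydroxymethylation as in step 10 gives the triol F4. tBu2Si(OTf)2 and 2,6-lutidine bridge O6 and O7 as the six-membered silylene F5 in preference to a five-membered ring across O5/O6, the selectivity known from 3′,5′-silylene protection of ribonucleosides. Benzoyl chloride, pyridine and DMAP acylate the one free hydroxyl at C5 to the silylene benzoate F6. HF·pyridine at 0 °C cleaves the cyclic silylene ahead of the two silyl ethers and delivers 18.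

2. Step 8. What may go wrong: slow carbene addition to an alkene deactivated by two allylic C–O bonds, with saponification of the benzoate at the interface gaining ground. The fallback sets out from 8 and comes back at 16; the carbene is added before the ester is in place. TESCl and imidazole give the triethylsilyl ether F7. The same phase-transfer conditions add dibromocarbene to this ester-free alkene and give the dibromocyclopropane F8 (expected mainly on the face of the C3 silyl ether; either face serves). PPTS in MeOH at 0 °C removes the triethylsilyl group selectively and gives the cyclopropyl carbinol F9. Mitsunobu esterification with 9 inverts C5 and gives the benzoate F10, the cyclopropane epimer of 12, which under the conditions of step 9 passes through the same cation 13 and returns 16.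

3. Step 5. What may go wrong: poor facial selectivity in the addition to the aldehyde. The fallback sets out from 5 and comes back at 10; both epimers are used. The 3-epimer of 7, dienol F11, is carried through the metathesis of step 6 to the trans-cyclopentenol F12. F12 already has the C5 configuration of the target and is benzoylated with retention (benzoyl chloride, pyridine, DMAP) to 10, while 8 reaches 10 by the inverting Mitsunobu reaction of step 7.

**Further compounds**

F1 | step 9 | 2,3-dibromo-5,6-bis(tert-butyldimethylsilyloxy)cyclohex-3-en-1-yl benzoate (allylic bromide trans to the benzoate) | BrC1=C[C@H](O[Si](C)(C)C(C)(C)C)[C@@H](O[Si](C)(C)C(C)(C)C)[C@H](OC(=O)c2ccccc2)[C@H]1Br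
F2 | step 9 | 2-bromo-5,6-bis(tert-butyldimethylsilyloxy)cyclohexa-1,3-diene (silyl ethers trans) | BrC1=C[C@H](O[Si](C)(C)C(C)(C)C)[C@@H](O[Si](C)(C)C(C)(C)C)C=C1
F3 | step 9 | 3-bromo-5,6-bis(tert-butyldimethylsilyloxy)cyclohex-3-ene-1,2-diol (1,2-cis, anti to the C4 silyl ether) | BrC1=C[C@H](O[Si](C)(C)C(C)(C)C)[C@@H](O[Si](C)(C)C(C)(C)C)[C@H](O)[C@@H]1O
F4 | step 9 | 3-(hydroxymethyl)-5,6-bis(tert-butyldimethylsilyloxy)cyclohex-3-ene-1,2-diol | OCC1=C[C@H](O[Si](C)(C)C(C)(C)C)[C@@H](O[Si](C)(C)C(C)(C)C)[C@H](O)[C@@H]1O
F5 | step 9 | 6,7-O-(di-tert-butylsilylene) derivative of F4 with free C5 hydroxyl | CC(C)(C)[Si]1(C(C)(C)C)OCC2=C[C@H](O[Si](C)(C)C(C)(C)C)[C@@H](O[Si](C)(C)C(C)(C)C)[C@H](O)[C@@H]2O1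
F6 | step 9 | 5-O-benzoate of the 6,7-O-(di-tert-butylsilylene) compound | CC(C)(C)[Si]1(C(C)(C)C)OCC2=C[C@H](O[Si](C)(C)C(C)(C)C)[C@@H](O[Si](C)(C)C(C)(C)C)[C@H](OC(=O)c3ccccc3)[C@@H]2O1
F7 | step 8 | triethylsilyl ether of 8 | C1=C[C@H](O[Si](C)(C)C(C)(C)C)[C@@H](O[Si](C)(C)C(C)(C)C)[C@H]1O[Si](CC)(CC)CC
F8 | step 8 | 6,6-dibromo-3,4-bis(tert-butyldimethylsilyloxy)-2-(triethylsilyloxy)bicyclo[3.1.0]hexane (cyclopropane on the face of the C3 silyl ether) | BrC1(Br)[C@@H]2[C@H](O[Si](C)(C)C(C)(C)C)[C@@H](O[Si](C)(C)C(C)(C)C)[C@@H](O[Si](CC)(CC)CC)[C@H]12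
F9 | step 8 | 6,6-dibromo-3,4-bis(tert-butyldimethylsilyloxy)bicyclo[3.1.0]hexan-2-ol (hydroxyl cis to the adjacent silyl ether) | BrC1(Br)[C@@H]2[C@H](O[Si](C)(C)C(C)(C)C)[C@@H](O[Si](C)(C)C(C)(C)C)[C@@H](O)[C@H]12
F10 | step 8 | 6,6-dibromo-3,4-bis(tert-butyldimethylsilyloxy)bicyclo[3.1.0]hexan-2-yl benzoate, cyclopropane epimer of 12 | BrC1(Br)[C@@H]2[C@H](O[Si](C)(C)C(C)(C)C)[C@@H](O[Si](C)(C)C(C)(C)C)[C@H](OC(=O)c3ccccc3)[C@H]12
F11 | step 5 | (3R,4S,5S)-4,5-bis(tert-butyldimethylsilyloxy)hepta-1,6-dien-3-ol | C=C[C@@H](O)[C@H](O[Si](C)(C)C(C)(C)C)[C@@H](O[Si](C)(C)C(C)(C)C)C=C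
F12 | step 5 | (1R,4S,5S)-4,5-bis(tert-butyldimethylsilyloxy)cyclopent-2-en-1-ol | C1=C[C@H](O[Si](C)(C)C(C)(C)C)[C@@H](O[Si](C)(C)C(C)(C)C)[C@@H]1O
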